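Locants follow carotenoid numbering: ring A is C1–C6 (C1 carries the gem-dimethyl group), the chain runs C7–C15 and C15'–C7', ring B is C1'–C6' and ring C is the dihydrofuran O/C5'/C6'/C7'/C8'.

## Analysis of the target

The target is all-E (3S,5R,6R,3'S,5'R,8'R)-5',8'-epoxy-5,6,5',8'-tetrahydro-β,β-carotene-3,5,6,3'-tetrol: a conjugated octaene (C7=C8 to C9'=C10') that ends in the cyclohexanetriol ring A on one side and, through sp3 C8', in a 2,5-dihydrofuran (ring C) fused to a cyclohexanol (ring B) on the other. The six stereocentres sit in two remote clusters (C3, C5, C6 and C3', C5', C8'), so each end has to be made enantiopure by itself. In ring A, C3–O and C5–O are trans, and C5–O and C6–O are trans-diaxial in the chair that keeps C3–O, the C5 methyl and C7 equatorial. In rings B/C, C5'–O is trans to C3'–O and the chain on C8' is trans to the C5' methyl. C3/C5 and C3'/C5' have the same configuration, so one building block can serve both ends. The polyene is sensitive to light, oxygen and acid; the tertiary allylic C6–OH ionises in acid and is then captured by C5–OH, and the doubly allylic C8'–O bond epimerises in acid, so all late steps must be neutral or basic. The feature on which the strategy rests is that the C5 carbinol oxygen of ring A is axial on the ring face that also carries the axial C1 methyl, the face reagents avoid. Oxidation of a ring enolate or alkene would therefore give the C5 epimer, and C5 is instead made by forming the C5–C6 bond onto a C5 ketone.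

## Retrosynthetic reasoning

**28 from 27.** The last operation only removes the silyl ethers on C3–O, C3'–O and C5–O. Fluoride is chosen because neither end group tolerates acid.

**27 from 26 and 21; 26 from 16 and 25.** The chain is cut at C11'=C12' and at C11=C12 into C15 + C10 + C15. Both bonds are disubstituted E-alkenes next to methyl-bearing carbons, where a phosphonate olefination is reliably E-selective. The central piece 25 is symmetric and comes from dialdehyde 22. Both end pieces are used as aldehydes. The ring A aldehyde 16 is coupled first, because the anion of 26 is conjugated only to a free C6 hydroxyl, which cannot leave. The furanoid aldehyde 21 is coupled last and meets base only as an electrophile.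

**21 from 20; 20 from 8 and 17 through 19 and 18.** Ring C is opened at O–C8'. The C5' oxygen is already present with the right configuration in ketol 8, and C6' is sp2 in the target, so its configuration in the precursors is irrelevant. The forward step has to ionise the tertiary allylic C6'–OH of 20 and let the C5' hydroxyl close on C8' while the (E)-geometry of C7'=C8' is kept. The aldehyde of 20 is there to hold the positive charge at C6'. The C6'–C7' bond is made by adding the acetylide of 17 to the ketone of 8, and the (E)-alkene by trans-reduction of the propargylic alcohol.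

**16 from 12 and 13; 12 from 8 through 11, 10 and 9.** The C7=C8 bond is cut so that the five-carbon phosphonate 13 brings C8–C11. In ring A the C6 carbinol must carry its oxygen trans to C5–O. A carbon nucleophile adding to the C6 ketone would enter from the open face and give the C6 epimer, which is harmless for rings B/C but wrong here. The ketone is therefore methylenated and the oxygen is brought in from the open face by dihydroxylation of the exocyclic alkene 10, with the C5 silyl ether of 9 adding to the shielding of the other face.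

**8 from 7 (key step).** Ring A is opened at C5–C6. A carbene-catalysed crossed benzoin turns the C6 aldehyde of 7 into an acyl anion equivalent that adds to the C5 methyl ketone. This makes the tertiary carbinol by C–C bond formation under catalyst control, closes the ring, and leaves C6 as a ketone that both branches need.

**7 from 5; 5 from 4; 4 from 2 and 3; 2 from 1.** Both carbonyl groups of 7 are unmasked in one ozonolysis of diene 5: the vinyl group on the quaternary carbon gives the aldehyde and the isopropenyl group gives the methyl ketone. The C3 stereocentre is set by catalytic asymmetric methallylation of aldehyde 2. A six-membered cycloalkene as the source of 7 was weighed. It would need an enantioselective reduction of a ketone whose two α-methylene groups are nearly alike, which is not reliable enough for the first stereocentre.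

**25 from 22 through 23 and 24.** Reduction, bromination and a Michaelis–Arbuzov reaction convert the dialdehyde into the bisphosphonate without touching the triene geometry.

## Alternatives that were turned down

**Alternative 1:** The oxolane is disconnected at C5'–O. C8' is made first as a secondary carbinol by a separate reagent-controlled step on a 7',8'-saturated chain. A 5',6'-epoxide function on the face of the C3' oxygen is then opened at C5' by that hydroxyl under camphorsulfonic acid with inversion, giving the hydroxy-oxolane A1, which still has to lose the C6' hydroxyl toward C7'. In its favour, C8' never passes through a cation and C5' is set by a stereospecific inversion. Against it, the opening is a 5-endo attack at a fully substituted epoxide carbon under acid that can equally ionise C5' or C6', and A1 needs a further dehydration. The route also gives no answer for ring A, where a hydrolytic opening of the same epoxide has no secure regiochemistry. On control of C8' this alternative is stronger than the chosen route. The chosen route offers one ketol (8) for both end groups and a C5/C5' centre set in a catalytic C–C bond formation, not by a face-selective epoxidation followed by an acid opening.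

**Alternative 2:** Ring A is disconnected at C1–C6. The carbinol carbon of (R)-linalool A2 becomes C5, and Fe(acac)3/PhSiH3 transfers a hydrogen atom to the C1=C2 alkene so that the tertiary C1 radical adds to the C6 ketone, giving the protected triol A3 with C7 already in place as a silyloxymethyl group. In its favour, A3 corresponds to a protected form of diol 11, so the methylenation and dihydroxylation of the chosen route would be saved; on step count for ring A it is at least as strong. Against it, the radical must add to a ketone next to a fully substituted carbinol, the C6 configuration is decided in a congested radical chair with no clear bias toward C6–O trans to C5–O, and the C3 oxygen has to be introduced on the open chain with separate control. A3 also cannot serve rings B/C without removing the C6 oxygen again. The chosen route sets C6 from an identifiable open face and uses 8 for both ends.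

**Alternative 3:** Ring C is disconnected at O–C8' of an allene spanning C6'=C7'=C8' that is conjugated to C9'=C10'. Ph3PAuCl/AgBF4 (cationic monovalent gold) activates C7'=C8', the C5' hydroxyl adds to C8' in a 5-endo cyclisation, and the allene axis is transferred to C8', giving the bis-silyl ether A4. In its favour, the transfer is stereospecific by mechanism, the conditions are neutral, and the allene can be reached from the same kind of ketone as 8. Against it, the axis must first be made configurationally pure by an SN2' substitution at a tertiary propargylic centre, so the configuration of the C6' carbinol matters there. Cationic gold can also scramble allene axes. The strategy does not address ring A. On C8' this alternative is the stronger one, because the chosen ring closure relies on the geometric memory of an allyl cation. The chosen route offers a C6' centre whose configuration is irrelevant, no chirality relay, and a ketol shared by both ends.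

Key step: step 5

## Remarks

- Compounds 1, 3, 13, 17 and 22 are taken as catalogue compounds.
- The ring carbon that becomes C6' is formed without control in step 13 and is flattened in step 16; 18–20 are therefore written without a descriptor at that carbon.
- Which antipode of the triazolium salt matches the substrate cannot be derived with certainty; the route is written for the one that gives ketol 8.

## Route

Step 1
Reactants: 1 methyl 3,3-dimethylpent-4-enoate
Product: 2 3,3-dimethylpent-4-enal
Conditions: i-Bu2AlH (1.05 equiv), CH2Cl2, −78 °C; aq. potassium sodium tartrate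
Reagents that add atoms: none
Why: Partial ester reduction; the aluminium hemiacetal is stable at −78 °C and gives the aldehyde only on work-up. The volatile aldehyde is used crude.

Step 2
Reactants: 2 3,3-dimethylpent-4-enal; 3 tributyl(2-methylprop-2-en-1-yl)stannane
Product: 4 (4R)-2,6,6-trimethylocta-1,7-dien-4-ol
Conditions: (R)-BINOL (0.2 equiv), Ti(OiPr)4 (0.1 equiv), 4 Å MS, CH2Cl2, −20 °C; aq. NaHCO3
Reagents that add atoms: none
Why: Keck asymmetric allylation; the BINOL–titanium Lewis acid binds the aldehyde and the methallylstannane attacks one carbonyl face, (R)-BINOL giving the (R) carbinol because the aldehyde residue outranks the methallyl group. This sets C3 and C3' of the target; any minor enantiomer becomes a separable diastereomer in step 5.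

Step 3
Reactants: 4 (4R)-2,6,6-trimethylocta-1,7-dien-4-ol
Product: 5 tert-butyldimethyl{[(4R)-2,6,6-trimethylocta-1,7-dien-4-yl]oxy}silane
Conditions: TBSCl (1.3 equiv), imidazole, DMF, 25 °C
Reagents that add atoms: tert-butyldimethylsilyl chloride, CC(C)(C)[Si](C)(C)Cl
Why: Standard silylation of a secondary alcohol; the ether survives ozone, amine base, titanium and osmium reagents and hydride, and is removed by fluoride at the end.

Step 4
Reactants: 5 tert-butyldimethyl{[(4R)-2,6,6-trimethylocta-1,7-dien-4-yl]oxy}silane
Product: 7 (4S)-4-[(tert-butyldimethylsilyl)oxy]-2,2-dimethyl-6-oxoheptanal, via bis-ozonide 6 (not isolated)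
Conditions: O3, CH2Cl2, −78 °C; then PPh3 (2.5 equiv), −78 → 25 °C
Reagents that add atoms: ozone, [O-][O+]=O
Why: Ozonolysis of both C=C bonds; the vinyl group on the quaternary carbon gives the neopentyl aldehyde and the isopropenyl group the methyl ketone, each with loss of formaldehyde. Neutral reduction of the ozonides avoids β-elimination of the silyloxy ketone; the stereocentre is not touched (the descriptor changes by priority only).

Step 5
Reactants: 7 (4S)-4-[(tert-butyldimethylsilyl)oxy]-2,2-dimethyl-6-oxoheptanal
Product: 8 (2R,4S)-4-[(tert-butyldimethylsilyl)oxy]-2-hydroxy-2,6,6-trimethylcyclohexan-1-one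
Conditions: cis-2-(pentafluorophenyl)-5a,10b-dihydro-4H,6H-indeno[2,1-b][1,2,4]triazolo[4,3-d][1,4]oxazin-2-ium tetrafluoroborate (0.15 equiv, used as whichever enantiomer delivers (2R,4S)-8), Et3N (0.15 equiv), toluene (0.05 M), 25–40 °C, argon
Reagents that add atoms: none
Why: Deprotonation of the triazolium salt gives the carbene, which adds to the C6 aldehyde of 7; proton transfer gives the Breslow enaminol, whose C6 attacks the C5 ketone, and release of the carbene leaves the α-ketol. The closest known reaction type is the intramolecular crossed aldehyde–ketone benzoin cyclisation under chiral bicyclic triazolium catalysis, which gives five- and six-membered tertiary α-ketols, aliphatic ones included. Ring A closes in a 6-exo-trig mode on the ketone carbonyl, forming the C5–C6 bond. The new stereocentre C5 is set by the catalyst, whose aminoindanol wall leaves one face of the enaminol open, acting together with a chair in which the C3 silyloxy group and the C5 methyl are equatorial (an axial C5 methyl would meet the axial C1 methyl), so that the C5 oxygen ends axial and trans to C3–O. Chemoselectivity is built into 7: only the aldehyde can become the acyl anion equivalent, its α-carbon is quaternary and cannot enolise, and the neopentyl position slows intermolecular homo-benzoin. What has to be held back is the aldol of the C4 enolate onto the aldehyde and β-elimination of the C3 silyloxide, hence the weak amine base at low loading. A minor enantiomer of 7 from step 2 gives a diastereomeric ketol under catalyst control and is removed here by chromatography.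

Step 6
Reactants: 8 (2R,4S)-4-[(tert-butyldimethylsilyl)oxy]-2-hydroxy-2,6,6-trimethylcyclohexan-1-one
Product: 9 (2R,4S)-4-[(tert-butyldimethylsilyl)oxy]-2,6,6-trimethyl-2-[(triethylsilyl)oxy]cyclohexan-1-one
Conditions: Et3SiOTf (1.5 equiv), 2,6-lutidine (2.5 equiv), CH2Cl2, −78 → 0 °C
Reagents that add atoms: triethylsilyl trifluoromethanesulfonate, CC[Si](CC)(CC)OS(=O)(=O)C(F)(F)F
Why: A silyl triflate is needed for the hindered tertiary hydroxyl. The ether prevents α-ketol rearrangement and titanium alkoxide formation in step 7 and adds bulk to the ring face it occupies for step 8.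

Step 7
Reactants: 9 (2R,4S)-4-[(tert-butyldimethylsilyl)oxy]-2,6,6-trimethyl-2-[(triethylsilyl)oxy]cyclohexan-1-one
Product: 10 tert-butyldimethyl({(1S,3R)-3,5,5-trimethyl-4-methylidene-3-[(triethylsilyl)oxy]cyclohexyl}oxy)silane
Conditions: Cp2TiMe2 (3 equiv), toluene, 70 °C, dark
Reagents that add atoms: dimethyltitanocene, C[Ti](C)(C1C=CC=C1)C1C=CC=C1
Why: Petasis methylenation; loss of methane gives Cp2Ti=CH2, which adds to the ketone in a [2+2] cycloaddition and cycloreverts to the alkene. The small, non-basic titanium carbene reaches a ketone flanked by two fully substituted carbons where phosphorus ylides fail, and it leaves silyl ethers alone.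

Step 8
Reactants: 10 tert-butyldimethyl({(1S,3R)-3,5,5-trimethyl-4-methylidene-3-[(triethylsilyl)oxy]cyclohexyl}oxy)silane
Product: 11 (1S,2R,4S)-4-[(tert-butyldimethylsilyl)oxy]-1-(hydroxymethyl)-2,6,6-trimethyl-2-[(triethylsilyl)oxy]cyclohexan-1-ol
Conditions: OsO4 (0.05 equiv), N-methylmorpholine N-oxide (2 equiv), acetone/H2O (5:1), 25–40 °C; aq. Na2SO3
Reagents that add atoms: N-methylmorpholine N-oxide, C[N+]1([O-])CCOCC1; water, O
Why: Catalytic OsO4 dihydroxylation ([3+2] cycloaddition, osmate hydrolysis, reoxidation by the N-oxide). In the chair of 10 the C5 silyloxy group and one C1 methyl are axial on the same face, so OsO4 adds to the exocyclic alkene from the other face; the C6 oxygen ends trans to C5–O and C7 equatorial, which is the C6 configuration of the target.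

Step 9
Reactants: 11 (1S,2R,4S)-4-[(tert-butyldimethylsilyl)oxy]-1-(hydroxymethyl)-2,6,6-trimethyl-2-[(triethylsilyl)oxy]cyclohexan-1-ol
Product: 12 (1R,2R,4S)-4-[(tert-butyldimethylsilyl)oxy]-1-hydroxy-2,6,6-trimethyl-2-[(triethylsilyl)oxy]cyclohexane-1-carbaldehyde
Conditions: SO3·pyridine (3 equiv), DMSO, i-Pr2NEt, CH2Cl2, 0 °C
Reagents that add atoms: none
Why: Parikh–Doering oxidation of the primary alcohol; the tertiary hydroxyl cannot be oxidised and an activated-DMSO oxidant does not cleave the glycol. The aldehyde has no α-hydrogen, so C6 cannot epimerise.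

Step 10
Reactants: 12 (1R,2R,4S)-4-[(tert-butyldimethylsilyl)oxy]-1-hydroxy-2,6,6-trimethyl-2-[(triethylsilyl)oxy]cyclohexane-1-carbaldehyde; 13 ethyl (2E)-4-(diethoxyphosphoryl)-3-methylbut-2-enoate
Product: 14 ethyl (2E,4E)-5-{(1R,2R,4S)-4-[(tert-butyldimethylsilyl)oxy]-1-hydroxy-2,6,6-trimethyl-2-[(triethylsilyl)oxy]cyclohexyl}-3-methylpenta-2,4-dienoate
Conditions: 13 (1.5 equiv), LiN(SiMe3)2 (1.4 equiv), THF, −78 °C; then 12, −78 → 0 °C
Reagents that add atoms: none
Why: Horner–Wadsworth–Emmons olefination; the stabilised allylic phosphonate anion gives the (E)-C7=C8 bond and the (E,E)-dienoate is the preferred isomer, any 9Z isomer being removed by chromatography. The anion is a weaker base than a tertiary alkoxide, so the C6 hydroxyl stays protonated and the α-hydroxy aldehyde is not pushed toward rearrangement.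

Step 11
Reactants: 14 ethyl (2E,4E)-5-{(1R,2R,4S)-4-[(tert-butyldimethylsilyl)oxy]-1-hydroxy-2,6,6-trimethyl-2-[(triethylsilyl)oxy]cyclohexyl}-3-methylpenta-2,4-dienoate
Product: 15 (2E,4E)-5-{(1R,2R,4S)-4-[(tert-butyldimethylsilyl)oxy]-1-hydroxy-2,6,6-trimethyl-2-[(triethylsilyl)oxy]cyclohexyl}-3-methylpenta-2,4-dien-1-ol
Conditions: i-Bu2AlH (3.5 equiv), CH2Cl2, −78 °C; aq. potassium sodium tartrate
Reagents that add atoms: none
Why: 1,2-Reduction of the dienoate to the allylic alcohol; silyl ethers and the tertiary hydroxyl are inert and the neutral work-up avoids ionisation at C6.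

Step 12
Reactants: 15 (2E,4E)-5-{(1R,2R,4S)-4-[(tert-butyldimethylsilyl)oxy]-1-hydroxy-2,6,6-trimethyl-2-[(triethylsilyl)oxy]cyclohexyl}-3-methylpenta-2,4-dien-1-ol
Product: 16 (2E,4E)-5-{(1R,2R,4S)-4-[(tert-butyldimethylsilyl)oxy]-1-hydroxy-2,6,6-trimethyl-2-[(triethylsilyl)oxy]cyclohexyl}-3-methylpenta-2,4-dienal
Conditions: MnO2 (activated, 20 equiv), CH2Cl2, 25 °C, dark
Reagents that add atoms: none
Why: Selective oxidation of the primary allylic alcohol on MnO2 under neutral conditions; the tertiary alcohol is inert.

Step 13
Reactants: 8 (2R,4S)-4-[(tert-butyldimethylsilyl)oxy]-2-hydroxy-2,6,6-trimethylcyclohexan-1-one; 17 (2E)-3-methylpent-2-en-4-yn-1-ol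
Product: 18 (2R,4S)-4-[(tert-butyldimethylsilyl)oxy]-1-[(3E)-5-hydroxy-3-methylpent-3-en-1-yn-1-yl]-2,6,6-trimethylcyclohexane-1,2-diol (epimers at C1)
Conditions: 17 (3 equiv), n-BuLi (6 equiv), THF, −78 → 0 °C; then 8, −78 → 0 °C; aq. NH4Cl
Reagents that add atoms: none
Why: 1,2-Addition of a lithium acetylide (O,C-dilithiated enynol) to a hindered ketone, the slim nucleophile of choice for such carbonyls; the first equivalent deprotonates the C5' hydroxyl. The new carbinol centre (C6') is irrelevant because it becomes sp2 in step 16.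

Step 14
Reactants: 18 (2R,4S)-4-[(tert-butyldimethylsilyl)oxy]-1-[(3E)-5-hydroxy-3-methylpent-3-en-1-yn-1-yl]-2,6,6-trimethylcyclohexane-1,2-diol
Product: 19 (2R,4S)-4-[(tert-butyldimethylsilyl)oxy]-1-[(1E,3E)-5-hydroxy-3-methylpenta-1,3-dien-1-yl]-2,6,6-trimethylcyclohexane-1,2-diol
Conditions: NaAlH2(OCH2CH2OCH3)2 (5 equiv), THF, 0 → 25 °C; aq. potassium sodium tartrate
Reagents that add atoms: none
Why: Alkoxide-directed trans-hydroalumination of the propargylic alcohol and protonolysis give the (E)-C7'=C8' alkene; the trisubstituted C9'=C10' bond is not reduced.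

Step 15
Reactants: 19 (2R,4S)-4-[(tert-butyldimethylsilyl)oxy]-1-[(1E,3E)-5-hydroxy-3-methylpenta-1,3-dien-1-yl]-2,6,6-trimethylcyclohexane-1,2-diol
Product: 20 (2E,4E)-5-{(2R,4S)-4-[(tert-butyldimethylsilyl)oxy]-1,2-dihydroxy-2,6,6-trimethylcyclohexyl}-3-methylpenta-2,4-dienal
Conditions: MnO2 (activated, 20 equiv), CH2Cl2, 25 °C, dark
Reagents that add atoms: none
Why: Only the primary allylic alcohol is oxidised; the two tertiary hydroxyls are inert. The aldehyde is installed before ring closure to make the diene electron-poor.

Step 16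
Reactants: 20 (2E,4E)-5-{(2R,4S)-4-[(tert-butyldimethylsilyl)oxy]-1,2-dihydroxy-2,6,6-trimethylcyclohexyl}-3-methylpenta-2,4-dienal
Product: 21 (2E)-3-{(2R,6S,7aR)-6-[(tert-butyldimethylsilyl)oxy]-4,4,7a-trimethyl-2,4,5,6,7,7a-hexahydro-1-benzofuran-2-yl}but-2-enal
Conditions: camphor-10-sulfonic acid (0.2 equiv), CH2Cl2, 0 → 25 °C; Et3N quench
Reagents that add atoms: none
Why: Dehydrative SN1' etherification, the diol counterpart of the epoxide-to-furanoid rearrangement: loss of water from the tertiary allylic C6' gives an allyl cation that is essentially a C6' tertiary cation beside an intact (E)-C7'=C8' bond, because the formyl group withholds charge from C8' and C10'. The axial C5' hydroxyl, fixed on the face opposite the C5' methyl, closes ring C onto the nearer lobe of C8' (5-endo), so the outside substituent C9' ends trans to the C5' methyl, which is 8'R. The silyl ether on C3' keeps that oxygen from competing for the cation.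

Step 17
Reactants: 22 (2E,4E,6E)-2,7-dimethylocta-2,4,6-trienedial
Product: 23 (2E,4E,6E)-2,7-dimethylocta-2,4,6-triene-1,8-diol
Conditions: NaBH4 (1 equiv), MeOH/THF, 0 °C, dark
Reagents that add atoms: none
Why: 1,2-Reduction of both conjugated aldehydes; the triene geometry is not affected.

Step 18
Reactants: 23 (2E,4E,6E)-2,7-dimethylocta-2,4,6-triene-1,8-diol
Product: 24 (2E,4E,6E)-1,8-dibromo-2,7-dimethylocta-2,4,6-triene
Conditions: PBr3 (0.75 equiv), pyridine (cat.), Et2O, −10 °C, dark
Reagents that add atoms: phosphorus tribromide, BrP(Br)Br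
Why: Bromide displaces the alkyl phosphite at the primary allylic carbons; low temperature and exclusion of light keep the all-E triene and avoid allylic transposition.

Step 19
Reactants: 24 (2E,4E,6E)-1,8-dibromo-2,7-dimethylocta-2,4,6-triene
Product: 25 tetraethyl [(2E,4E,6E)-2,7-dimethylocta-2,4,6-triene-1,8-diyl]bis(phosphonate)
Conditions: P(OEt)3 (6 equiv, neat), 100 °C
Reagents that add atoms: triethyl phosphite, CCOP(OCC)OCC
Why: Michaelis–Arbuzov reaction at both primary allylic bromides; bromoethane distils off.

Step 20
Reactants: 16 (2E,4E)-5-{(1R,2R,4S)-4-[(tert-butyldimethylsilyl)oxy]-1-hydroxy-2,6,6-trimethyl-2-[(triethylsilyl)oxy]cyclohexyl}-3-methylpenta-2,4-dienal; 25 tetraethyl [(2E,4E,6E)-2,7-dimethylocta-2,4,6-triene-1,8-diyl]bis(phosphonate)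
Product: 26 diethyl [(2E,4E,6E,8E,10E,12E)-13-{(1R,2R,4S)-4-[(tert-butyldimethylsilyl)oxy]-1-hydroxy-2,6,6-trimethyl-2-[(triethylsilyl)oxy]cyclohexyl}-2,7,11-trimethyltrideca-2,4,6,8,10,12-hexaen-1-yl]phosphonate
Conditions: 25 (3 equiv), KN(SiMe3)2 (1.1 equiv relative to 16), THF, −78 °C; then 16, −78 → 0 °C, dark
Reagents that add atoms: none
Why: Horner–Wadsworth–Emmons olefination of an allylic phosphonate anion with an enal gives the (E)-C11=C12 bond. The excess of the bisphosphonate keeps the reaction at mono-olefination; the surplus is recovered.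

Step 21
Reactants: 26 diethyl [(2E,4E,6E,8E,10E,12E)-13-{(1R,2R,4S)-4-[(tert-butyldimethylsilyl)oxy]-1-hydroxy-2,6,6-trimethyl-2-[(triethylsilyl)oxy]cyclohexyl}-2,7,11-trimethyltrideca-2,4,6,8,10,12-hexaen-1-yl]phosphonate; 21 (2E)-3-{(2R,6S,7aR)-6-[(tert-butyldimethylsilyl)oxy]-4,4,7a-trimethyl-2,4,5,6,7,7a-hexahydro-1-benzofuran-2-yl}but-2-enal
Product: 27 3,3'-bis-O-(tert-butyldimethylsilyl)-5-O-(triethylsilyl) ether of the target
Conditions: 26 (1.1 equiv), KN(SiMe3)2 (1.05 equiv), THF, −78 °C; then 21, −78 → −20 °C, dark
Reagents that add atoms: none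
Why: Second Horner–Wadsworth–Emmons olefination forms the (E)-C11'=C12' bond and completes the C40 chain. The anion is preformed, so 21 meets no free amide base and its C8' hydrogen (γ to the carbonyl) is not removed.

Step 22
Reactants: 27 3,3'-bis-O-(tert-butyldimethylsilyl)-5-O-(triethylsilyl) ether of the target
Product: 28 (3S,5R,6R,3'S,5'R,8'R)-5',8'-epoxy-5,6,5',8'-tetrahydro-β,β-carotene-3,5,6,3'-tetrol (the target)
Conditions: Bu4NF (6 equiv), THF, 25 °C (40 °C if the tertiary silyl ether is slow), dark, argon
Reagents that add atoms: none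
Why: Fluoride cleaves the three Si–O bonds under non-acidic conditions, so neither the tertiary allylic C6–OH nor the C8'–O ether is ionised and no stereocentre is touched.

## Compound list

1 | methyl 3,3-dimethylpent-4-enoate | C=CC(C)(C)CC(=O)OC | starting material
2 | 3,3-dimethylpent-4-enal | C=CC(C)(C)CC=O | intermediate
3 | tributyl(2-methylprop-2-en-1-yl)stannane | CCCC[Sn](CCCC)(CCCC)CC(C)=C | starting material
4 | (4R)-2,6,6-trimethylocta-1,7-dien-4-ol | C=CC(C)(C)C[C@H](O)CC(C)=C | intermediate
5 | tert-butyldimethyl{[(4R)-2,6,6-trimethylocta-1,7-dien-4-yl]oxy}silane | C=CC(C)(C)C[C@H](O[Si](C)(C)C(C)(C)C)CC(C)=C | intermediate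
6 | bis-ozonide of 5 (both C=C bonds as 1,2,4-trioxolanes, mixture at the trioxolane carbons) | C1(OCOO1)C(C)(C)C[C@H](O[Si](C)(C)C(C)(C)C)CC1(C)OCOO1 | intermediate (not isolated)
7 | (4S)-4-[(tert-butyldimethylsilyl)oxy]-2,2-dimethyl-6-oxoheptanal | O=CC(C)(C)C[C@H](O[Si](C)(C)C(C)(C)C)CC(C)=O | intermediate
8 | (2R,4S)-4-[(tert-butyldimethylsilyl)oxy]-2-hydroxy-2,6,6-trimethylcyclohexan-1-one | O=C1C(C)(C)C[C@H](O[Si](C)(C)C(C)(C)C)C[C@@]1(C)O | intermediate
9 | (2R,4S)-4-[(tert-butyldimethylsilyl)oxy]-2,6,6-trimethyl-2-[(triethylsilyl)oxy]cyclohexan-1-one | O=C1C(C)(C)C[C@H](O[Si](C)(C)C(C)(C)C)C[C@@]1(C)O[Si](CC)(CC)CC | intermediate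
10 | tert-butyldimethyl({(1S,3R)-3,5,5-trimethyl-4-methylidene-3-[(triethylsilyl)oxy]cyclohexyl}oxy)silane | C=C1C(C)(C)C[C@H](O[Si](C)(C)C(C)(C)C)C[C@@]1(C)O[Si](CC)(CC)CC | intermediate
11 | (1S,2R,4S)-4-[(tert-butyldimethylsilyl)oxy]-1-(hydroxymethyl)-2,6,6-trimethyl-2-[(triethylsilyl)oxy]cyclohexan-1-ol | OC[C@@]1(O)C(C)(C)C[C@H](O[Si](C)(C)C(C)(C)C)C[C@@]1(C)O[Si](CC)(CC)CC | intermediate
12 | (1R,2R,4S)-4-[(tert-butyldimethylsilyl)oxy]-1-hydroxy-2,6,6-trimethyl-2-[(triethylsilyl)oxy]cyclohexane-1-carbaldehyde | O=C[C@@]1(O)C(C)(C)C[C@H](O[Si](C)(C)C(C)(C)C)C[C@@]1(C)O[Si](CC)(CC)CC | intermediate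
13 | ethyl (2E)-4-(diethoxyphosphoryl)-3-methylbut-2-enoate | CCOC(=O)/C=C(\C)CP(=O)(OCC)OCC | starting material
14 | ethyl (2E,4E)-5-{(1R,2R,4S)-4-[(tert-butyldimethylsilyl)oxy]-1-hydroxy-2,6,6-trimethyl-2-[(triethylsilyl)oxy]cyclohexyl}-3-methylpenta-2,4-dienoate | CCOC(=O)/C=C(C)/C=C/[C@@]1(O)C(C)(C)C[C@H](O[Si](C)(C)C(C)(C)C)C[C@@]1(C)O[Si](CC)(CC)CC | intermediate
15 | (2E,4E)-5-{(1R,2R,4S)-4-[(tert-butyldimethylsilyl)oxy]-1-hydroxy-2,6,6-trimethyl-2-[(triethylsilyl)oxy]cyclohexyl}-3-methylpenta-2,4-dien-1-ol | OC/C=C(C)/C=C/[C@@]1(O)C(C)(C)C[C@H](O[Si](C)(C)C(C)(C)C)C[C@@]1(C)O[Si](CC)(CC)CC | intermediate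
16 | (2E,4E)-5-{(1R,2R,4S)-4-[(tert-butyldimethylsilyl)oxy]-1-hydroxy-2,6,6-trimethyl-2-[(triethylsilyl)oxy]cyclohexyl}-3-methylpenta-2,4-dienal | O=C/C=C(C)/C=C/[C@@]1(O)C(C)(C)C[C@H](O[Si](C)(C)C(C)(C)C)C[C@@]1(C)O[Si](CC)(CC)CC | intermediate
17 | (2E)-3-methylpent-2-en-4-yn-1-ol | OC/C=C(\C)C#C | starting material
18 | (2R,4S)-4-[(tert-butyldimethylsilyl)oxy]-1-[(3E)-5-hydroxy-3-methylpent-3-en-1-yn-1-yl]-2,6,6-trimethylcyclohexane-1,2-diol (C1 epimers) | OC/C=C(\C)C#CC1(O)C(C)(C)C[C@H](O[Si](C)(C)C(C)(C)C)C[C@@]1(C)O | intermediate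
19 | (2R,4S)-4-[(tert-butyldimethylsilyl)oxy]-1-[(1E,3E)-5-hydroxy-3-methylpenta-1,3-dien-1-yl]-2,6,6-trimethylcyclohexane-1,2-diol (C1 epimers) | OC/C=C(C)/C=C/C1(O)C(C)(C)C[C@H](O[Si](C)(C)C(C)(C)C)C[C@@]1(C)O | intermediate
20 | (2E,4E)-5-{(2R,4S)-4-[(tert-butyldimethylsilyl)oxy]-1,2-dihydroxy-2,6,6-trimethylcyclohexyl}-3-methylpenta-2,4-dienal (C1 epimers) | O=C/C=C(C)/C=C/C1(O)C(C)(C)C[C@H](O[Si](C)(C)C(C)(C)C)C[C@@]1(C)O | intermediate
21 | (2E)-3-{(2R,6S,7aR)-6-[(tert-butyldimethylsilyl)oxy]-4,4,7a-trimethyl-2,4,5,6,7,7a-hexahydro-1-benzofuran-2-yl}but-2-enal | O=C/C=C(C)/[C@H]1C=C2C(C)(C)C[C@H](O[Si](C)(C)C(C)(C)C)C[C@@]2(C)O1 | intermediate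
22 | (2E,4E,6E)-2,7-dimethylocta-2,4,6-trienedial | O=C/C(C)=C/C=C/C=C(C)/C=O | starting material
23 | (2E,4E,6E)-2,7-dimethylocta-2,4,6-triene-1,8-diol | OC/C(C)=C/C=C/C=C(C)/CO | intermediate
24 | (2E,4E,6E)-1,8-dibromo-2,7-dimethylocta-2,4,6-triene | BrC/C(C)=C/C=C/C=C(C)/CBr | intermediate
25 | tetraethyl [(2E,4E,6E)-2,7-dimethylocta-2,4,6-triene-1,8-diyl]bis(phosphonate) | CCOP(=O)(OCC)C/C(C)=C/C=C/C=C(C)/CP(=O)(OCC)OCC | intermediate
26 | diethyl [(2E,4E,6E,8E,10E,12E)-13-{(1R,2R,4S)-4-[(tert-butyldimethylsilyl)oxy]-1-hydroxy-2,6,6-trimethyl-2-[(triethylsilyl)oxy]cyclohexyl}-2,7,11-trimethyltrideca-2,4,6,8,10,12-hexaen-1-yl]phosphonate | CCOP(=O)(OCC)C/C(C)=C/C=C/C=C(C)/C=C/C=C(C)/C=C/[C@@]1(O)C(C)(C)C[C@H](O[Si](C)(C)C(C)(C)C)C[C@@]1(C)O[Si](CC)(CC)CC | intermediate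
27 | 3,3'-bis-O-(tert-butyldimethylsilyl)-5-O-(triethylsilyl) ether of the target | CC(/C=C/C=C(C)/C=C/[C@@]1(O)C(C)(C)C[C@H](O[Si](C)(C)C(C)(C)C)C[C@@]1(C)O[Si](CC)(CC)CC)=C\C=C\C=C(C)\C=C\C=C(/C)[C@H]1C=C2C(C)(C)C[C@H](O[Si](C)(C)C(C)(C)C)C[C@@]2(C)O1 | intermediate
28 | (3S,5R,6R,3'S,5'R,8'R)-5',8'-epoxy-5,6,5',8'-tetrahydro-β,β-carotene-3,5,6,3'-tetrol | CC(/C=C/C=C(C)/C=C/[C@@]1(O)C(C)(C)C[C@H](O)C[C@@]1(C)O)=C\C=C\C=C(C)\C=C\C=C(/C)[C@H]1C=C2C(C)(C)C[C@H](O)C[C@@]2(C)O1 | target

## Step count and least certain steps

Total: 22 steps. Longest linear sequence: 15 steps (steps 1–12, 20, 21, 22). The furanoid branch (steps 13–16) leaves the main line at 8 and the C10 branch (steps 17–19) is separate.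

**Step 5 (key step).** The neopentyl aldehyde may form the Breslow intermediate slowly. The base-mediated aldol of the C4 enolate onto the aldehyde, β-elimination of the silyloxide, or a mismatched facial preference leading to the C5 epimer could then take over; retro-benzoin equilibration could also erode the ratio on long reaction times. Fallback from 7: a reductive pinacol cyclisation with SmI2 (THF, t-BuOH, −78 °C) should give the cis-diol (1S,2R,4S)-4-[(tert-butyldimethylsilyl)oxy]-2,6,6-trimethylcyclohexane-1,2-diol F1, with both oxygens held by samarium on one face and the C5 methyl equatorial for the same steric reason as in step 5. Oxidation of its secondary hydroxyl (SO3·pyridine, DMSO, i-Pr2NEt) returns to 8.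

**Step 16.** The C8' configuration depends on the allyl cation keeping its (E)-geometry. Rotation about C7'–C8' in the cation, or capture of the cation by water at C8' followed by re-ionisation, would let the 8'-epimer form; acetal formation between the diol and the aldehyde of another molecule is a further loss. Fallback from 20: the ring closure is run without regard to selectivity, and 21 is separated by chromatography on base-washed silica from its C8' epimer (2E)-3-{(2S,6S,7aR)-6-[(tert-butyldimethylsilyl)oxy]-4,4,7a-trimethyl-2,4,5,6,7,7a-hexahydro-1-benzofuran-2-yl}but-2-enal F2. F2 is returned to the cation manifold with a stronger acid (CF3CO2H, CH2Cl2) and separated again, so that the material ends as 21.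

**Step 7.** The ketone lies between two fully substituted carbons; the titanium carbene may fail to add, and prolonged heating may cost the tertiary silyl ether. Fallback from 9: Peterson olefination. Me3SiCH2Li with CeCl3 (THF, −78 °C) adds to the ketone to give the β-hydroxysilane (2R,4S)-4-[(tert-butyldimethylsilyl)oxy]-2,6,6-trimethyl-2-[(triethylsilyl)oxy]-1-[(trimethylsilyl)methyl]cyclohexan-1-ol F3 (configuration at C1 irrelevant), and KH (THF, 0 °C) eliminates it to 10.

**Step 8.** Osmylation of a 1,1-disubstituted alkene between two quaternary carbons may be too slow, and a long exposure to the aqueous medium may hydrolyse the tertiary silyl ether and weaken the facial bias. Fallback from 10: epoxidation with dimethyldioxirane (acetone, 0 °C), a smaller electrophile that follows the same facial preference, should give the spiro-epoxide tert-butyldimethyl({(3S,6S,8R)-4,4,8-trimethyl-8-[(triethylsilyl)oxy]-1-oxaspiro[2.5]octan-6-yl}oxy)silane, drawn with the epoxide oxygen trans to the C5 silyloxy group, F4. Opening at the methylene carbon with KOH in DMSO/H2O keeps the C6–O bond and returns to 11.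

**Step 10.** The aldehyde is neopentyl and α-oxygenated. Slow addition of the phosphonate anion would leave time for base-induced α-ketol ring expansion of 12, and the reagent can deliver some 9Z isomer. Fallback from 12: Takai olefination (CrCl2, CHI3, THF) gives the (E)-vinyl iodide (1R,2R,4S)-4-[(tert-butyldimethylsilyl)oxy]-1-[(E)-2-iodoethenyl]-2,6,6-trimethyl-2-[(triethylsilyl)oxy]cyclohexan-1-ol F5. Stille coupling of F5 with ethyl (2E)-3-(tributylstannyl)but-2-enoate (Pd2(dba)3, AsPh3, CuI, DMF) forms the C8–C9 bond with both alkene geometries retained and returns to 14.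

## Further compounds

F1 | step 5 | (1S,2R,4S)-4-[(tert-butyldimethylsilyl)oxy]-2,6,6-trimethylcyclohexane-1,2-diol | O[C@H]1C(C)(C)C[C@H](O[Si](C)(C)C(C)(C)C)C[C@@]1(C)O
F2 | step 16 | (2E)-3-{(2S,6S,7aR)-6-[(tert-butyldimethylsilyl)oxy]-4,4,7a-trimethyl-2,4,5,6,7,7a-hexahydro-1-benzofuran-2-yl}but-2-enal | O=C/C=C(C)/[C@@H]1C=C2C(C)(C)C[C@H](O[Si](C)(C)C(C)(C)C)C[C@@]2(C)O1
F3 | step 7 | (2R,4S)-4-[(tert-butyldimethylsilyl)oxy]-2,6,6-trimethyl-2-[(triethylsilyl)oxy]-1-[(trimethylsilyl)methyl]cyclohexan-1-ol | C[Si](C)(C)CC1(O)C(C)(C)C[C@H](O[Si](C)(C)C(C)(C)C)C[C@@]1(C)O[Si](CC)(CC)CC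
F4 | step 8 | tert-butyldimethyl({(3S,6S,8R)-4,4,8-trimethyl-8-[(triethylsilyl)oxy]-1-oxaspiro[2.5]octan-6-yl}oxy)silane | C1O[C@@]12C(C)(C)C[C@H](O[Si](C)(C)C(C)(C)C)C[C@@]2(C)O[Si](CC)(CC)CC
F5 | step 10 | (1R,2R,4S)-4-[(tert-butyldimethylsilyl)oxy]-1-[(E)-2-iodoethenyl]-2,6,6-trimethyl-2-[(triethylsilyl)oxy]cyclohexan-1-ol | I/C=C/[C@@]1(O)C(C)(C)C[C@H](O[Si](C)(C)C(C)(C)C)C[C@@]1(C)O[Si](CC)(CC)CC
A1 | alternative 1 | 6'-hydroxy-7',8'-dihydro furanoid C15 unit (C11' tert-butyldimethylsilyl ether) | CC(C)(C)[Si](C)(C)OC\C=C(/C)[C@H]1C[C@@]2(O)C(C)(C)C[C@H](O)C[C@@]2(C)O1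
A2 | alternative 2 | (R)-linalool | C=C[C@](C)(O)CCC=C(C)C
A3 | alternative 2 | protected ring A triol with C7 as a silyloxymethyl group | CC(C)(C)[Si](C)(C)OC[C@@]1(O)C(C)(C)C[C@H](O[Si](C)(C)C(C)(C)C)C[C@@]1(C)O[Si](C)(C)C
A4 | alternative 3 | C15 furanoid bis(tert-butyldimethylsilyl) ether | CC(C)(C)[Si](C)(C)OC\C=C(/C)[C@H]1C=C2C(C)(C)C[C@H](O[Si](C)(C)C(C)(C)C)C[C@@]2(C)O1
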